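**Retrosynthetic overview**
1. The target (2S,4S)-flavan-4-ol comes from (2S)-5,7-dimethoxy-8-prenylflavanone by substrate-controlled reduction of C4=O. The C8 prenyl group comes from a Stille coupling on the 8-iodide, made by iodination of (2S)-5,7-dimethoxyflavanone; the olefin is brought in only after the radical step because it would lie within reach of a C2 radical.
2. (2S)-5,7-Dimethoxyflavanone comes from a racemic fused cyclopropanol (a cyclopropa[b]benzofuran-6b-ol) and bromobenzene: the five-membered O-heterocycle is expanded by one carbon to the pyranone ring C, and in the same operation the C2–Ph bond and the C2 stereocentre are made.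
3. The cyclopropanol comes from 4,6-dimethoxybenzofuran-3(2H)-one by silyl enol ether formation and Simmons–Smith methylene transfer.
4. Enabling feature: in ring C, C2 carries the ring oxygen O1 and C4 is the carbinol/carbonyl carbon bound to ring A. In the precursor these two carbons are joined by the bond shared between the cyclopropane and the five-membered ring, so an oxygen-centred radical on the C4 carbinol cleaves exactly this bond, O1 stabilises the resulting C2 radical, and the cyclopropane CH2 becomes C3.
5. Ring order: ring A and the five-membered O-heterocycle are bought; the cyclopropane is fused on in step 2; ring C arises in step 3 by expansion of the five-membered ring; the phenyl ring enters intact.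

Key step: step 3

Remark (assumption): 4,6-dimethoxybenzofuran-3(2H)-one (1) is taken as a catalogue compound; the chiral ligand in step 3 is used as the enantiomer that leads to the 2S series, to be confirmed by correlation with material from the fallback.

**Route**

Step 1
Reactants: 1 dimethoxycoumaranone (4,6-dimethoxybenzofuran-3(2H)-one); 2 trimethylsilyl trifluoromethanesulfonate
Product: 3 silyl enol ether 4,6-dimethoxy-3-(trimethylsilyloxy)benzofuran
Conditions: TMSOTf, Et3N, CH2Cl2, 0 °C; non-aqueous work-up
Reagents that add atoms: trimethylsilyl trifluoromethanesulfonate (2), C[Si](C)(C)OS(=O)(=O)C(F)(F)F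
Why: Soft enolisation and O-silylation (silyl enol ether formation) of the coumaranone should be driven by aromatisation to the benzofuran, and no stereocentre is formed.

Step 2
Reactants: 3 silyl enol ether 4,6-dimethoxy-3-(trimethylsilyloxy)benzofuran; 4 diiodomethane
Product: 6 rac-4,6-dimethoxy-1a,6b-dihydro-1H-cyclopropa[b]benzofuran-6b-ol, via siloxycyclopropane 5 (not isolated)
Conditions: Et2Zn, CH2I2, CH2Cl2, 0 °C to rt; then K2CO3 (cat.), MeOH, 0 °C
Reagents that add atoms: diiodomethane (4), ICI
Why: Simmons–Smith cyclopropanation (Furukawa variant) of the electron-rich, doubly oxygenated C2=C3 enol ether bond should give the necessarily cis-fused racemic siloxycyclopropane, and mild methanolysis of the O–Si bond frees the tertiary cyclopropanol, whose two ring-fusion stereocentres are erased again in step 3.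

Step 3
Reactants: 6 rac-4,6-dimethoxy-1a,6b-dihydro-1H-cyclopropa[b]benzofuran-6b-ol; 7 bromobenzene
Product: 8 (2S)-5,7-dimethoxy-2-phenylchroman-4-one
Conditions: PhBr, NiBr2·glyme (10 mol %), tBu-BiOX (12 mol %, enantiomer giving the (2S) product), 4CzIPN (2 mol %), 2,4,6-collidine, MeCN, blue LEDs, rt
Reagents that add atoms: bromobenzene (7), Brc1ccccc1
Why: Proposed new method: excited 4CzIPN oxidises the electron-rich aryl carbinol 6 and, with collidine as proton acceptor, gives the O-centred radical, whose β-scission cleaves the internal C1a–C6b bond to the ring-expanded 4-oxochroman-2-yl radical; this radical is captured by the phenylnickel bromide complex formed from PhBr and zerovalent nickel, and reductive elimination from trivalent nickel makes the C2–Ph bond. The closest known reaction types are the racemic photoredox/nickel ring-opening arylation of cyclopropanols and tertiary cycloalkanols with aryl bromides, the FeCl3 ring expansion of 1-siloxy- and 1-hydroxybicyclo[n.1.0]alkanes, and the nickel-catalysed enantioselective arylation of cyclic α-oxy radicals; their combination on a fused cyclopropanol is new. The six-membered ring C is not closed by a cyclisation but arises by one-carbon ring expansion of the five-membered O-heterocycle when the bond it shares with the cyclopropane breaks. The only new stereocentre, C2, is set under catalyst control by the chiral BiOX ligand on nickel in the radical-capture/reductive-elimination sequence, and because the radical is planar both enantiomers of 6 converge. The step needs internal instead of external C–C scission and coupling instead of β-hydride elimination to the chromone: the ring oxygen on C1a secures the first by stabilising the secondary radical (the alternative is a primary radical), and the bidentate N,N-ligand with fast reductive elimination from trivalent nickel is relied on for the second.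

Step 4
Reactants: 8 (2S)-5,7-dimethoxy-2-phenylchroman-4-one; 9 N-iodosuccinimide
Product: 10 (2S)-8-iodo-5,7-dimethoxy-2-phenylchroman-4-one
Conditions: NIS, CF3CO2H (cat.), MeCN, 0 °C
Reagents that add atoms: N-iodosuccinimide (9), O=C1CCC(=O)N1I
Why: Electrophilic aromatic iodination of the phloroglucinol-type ring A is expected at C8, which is para to the 5-methoxy group and flanked by the tied-back ring oxygen, rather than at C6 between two methoxy groups, and the C2 stereocentre is not touched.

Step 5
Reactants: 10 (2S)-8-iodo-5,7-dimethoxy-2-phenylchroman-4-one; 11 tributyl(3-methylbut-2-en-1-yl)stannane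
Product: 12 (2S)-5,7-dimethoxy-8-(3-methylbut-2-en-1-yl)-2-phenylchroman-4-one
Conditions: Pd(PPh3)4 (cat.), DMF, 90 °C
Reagents that add atoms: tributyl(3-methylbut-2-en-1-yl)stannane (11), CCCC[Sn](CCCC)(CCCC)CC=C(C)C
Why: Stille cross-coupling should transfer the prenyl group with reductive elimination at the less substituted allyl terminus (linear prenyl arene), and its neutral conditions avoid the base that would racemise the flavanone by retro-oxa-Michael ring opening.

Step 6
Reactants: 12 (2S)-5,7-dimethoxy-8-(3-methylbut-2-en-1-yl)-2-phenylchroman-4-one
Product: 13 (2S,4S)-5,7-dimethoxy-8-(3-methylbut-2-en-1-yl)-2-phenylchroman-4-ol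
Conditions: NaBH4, MeOH/THF, 0 °C; NaHCO3 work-up (no acid)
Reagents that add atoms: none
Why: Substrate-controlled borohydride reduction should deliver hydride to C4 along the axial trajectory of the half-chair with equatorial 2-phenyl, giving the equatorial 4-OH cis to the phenyl group, which is the (2S,4S) alcohol.

**Compound list**
1 | 4,6-dimethoxybenzofuran-3(2H)-one | COc1cc(OC)c2c(c1)OCC2=O | starting material
2 | trimethylsilyl trifluoromethanesulfonate | C[Si](C)(C)OS(=O)(=O)C(F)(F)F | starting material
3 | 4,6-dimethoxy-3-(trimethylsilyloxy)benzofuran | COc1cc(OC)c2c(O[Si](C)(C)C)coc2c1 | intermediate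
4 | diiodomethane | ICI | starting material
5 | rac-4,6-dimethoxy-6b-(trimethylsilyloxy)-1a,6b-dihydro-1H-cyclopropa[b]benzofuran (cis-fused racemate) | COc1cc(OC)c2c(c1)OC1CC12O[Si](C)(C)C | intermediate (not isolated)
6 | rac-4,6-dimethoxy-1a,6b-dihydro-1H-cyclopropa[b]benzofuran-6b-ol (cis-fused racemate) | COc1cc(OC)c2c(c1)OC1CC12O | intermediate
7 | bromobenzene | Brc1ccccc1 | starting material
8 | (2S)-5,7-dimethoxy-2-phenylchroman-4-one | COc1cc(OC)c2c(c1)O[C@H](c1ccccc1)CC2=O | intermediate
9 | N-iodosuccinimide | O=C1CCC(=O)N1I | starting material
10 | (2S)-8-iodo-5,7-dimethoxy-2-phenylchroman-4-one | COc1cc(OC)c2c(c1I)O[C@H](c1ccccc1)CC2=O | intermediate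
11 | tributyl(3-methylbut-2-en-1-yl)stannane | CCCC[Sn](CCCC)(CCCC)CC=C(C)C | starting material
12 | (2S)-5,7-dimethoxy-8-(3-methylbut-2-en-1-yl)-2-phenylchroman-4-one | COc1cc(OC)c2c(c1CC=C(C)C)O[C@H](c1ccccc1)CC2=O | intermediate
13 | (2S,4S)-5,7-dimethoxy-8-(3-methylbut-2-en-1-yl)-2-phenylchroman-4-ol (2,4-cis) | COc1cc(OC)c2c(c1CC=C(C)C)O[C@H](c1ccccc1)C[C@@H]2O | target

**Step count and risk**
Total steps: 6. Longest linear sequence: 6 (from 1).

Steps most likely to fail:

Step 3 (Proposed new method). Three processes may go wrong: capture of the ring-expanded C2 radical by nickel may lose to β-hydride elimination towards the chromone; scission of the external cyclopropane bond may compete and lead to benzylation at the exocyclic carbon; enantiocontrol at the radical-capture stage may be poor. The fallback separates ring expansion and C2–Ph bond formation into known operations. It sets out from 6: FeCl3 in DMF at 0 °C opens the cyclopropanol by the same alkoxy-radical β-scission and traps the C2 radical as the chloride, giving 2-chloro-5,7-dimethoxychroman-4-one F1. NaOAc in MeOH then eliminates HCl to 5,7-dimethoxy-4H-chromen-4-one F2. Rhodium-catalysed asymmetric 1,4-addition of PhB(OH)2 ([RhOH(cod)]2 with a chiral electron-poor biaryl bisphosphine of the MeO-F12-BIPHEP type, aqueous toluene, ligand antipode chosen for the 2S series) gives (2S)-5,7-dimethoxyflavanone, so the route is rejoined at 8.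

Step 4. Positional selectivity between C8 and C6 may be poor, or a second iodination may follow, because in the flavanone O1 is a good donor and activates C6 as well. The fallback moves the halogenation to the chromone oxidation level, where O1 is a vinylogous ester oxygen and a weaker donor, so that C8 (para to the 5-methoxy group) is favoured. It sets out from 6 and passes through 2-chloro-5,7-dimethoxychroman-4-one F1 to 5,7-dimethoxy-4H-chromen-4-one F2 as described above. NIS then gives 8-iodo-5,7-dimethoxy-4H-chromen-4-one F3, Stille coupling with 11 gives 5,7-dimethoxy-8-(3-methylbut-2-en-1-yl)-4H-chromen-4-one F4, and the rhodium-catalysed asymmetric 1,4-addition of PhB(OH)2 delivers the prenylated flavanone, so the route is rejoined at 12.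

Step 2. Carbenoid addition to the benzofuran C2=C3 bond may be slow because the furan ring has to give up its aromaticity, so that desilylation and C-methylation of the resulting zinc enolate take over. The fallback builds the cyclopropane by nucleophilic instead of electrophilic methylene transfer. It sets out from 3: NCS in THF at −78 °C gives 2-chloro-4,6-dimethoxybenzofuran-3(2H)-one F5. Bis(iodozincio)methane CH2(ZnI)2 adds to the ketone and the remaining C–Zn bond displaces the neighbouring chloride (the known cyclopropanol synthesis from carbonyl compounds with an α-leaving group), which after aqueous work-up gives the cyclopropanol, so the route is rejoined at 6.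

**Further compounds**
F1 | step 3 | 2-chloro-5,7-dimethoxychroman-4-one (racemate) | COc1cc(OC)c2c(c1)OC(Cl)CC2=O
F2 | step 3 | 5,7-dimethoxy-4H-chromen-4-one | COc1cc(OC)c2c(c1)occc2=O
F3 | step 4 | 8-iodo-5,7-dimethoxy-4H-chromen-4-one | COc1cc(OC)c2c(c1I)occc2=O
F4 | step 4 | 5,7-dimethoxy-8-(3-methylbut-2-en-1-yl)-4H-chromen-4-one | COc1cc(OC)c2c(c1CC=C(C)C)occc2=O
F5 | step 2 | 2-chloro-4,6-dimethoxybenzofuran-3(2H)-one (racemate) | COc1cc(OC)c2c(c1)OC(Cl)C2=O
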